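## Structural features

- The target is a C25 furanoterpenoid tetronic acid. Ring T is a 4-hydroxy-3-methylfuran-2(5H)-one (O1, C2 lactone carbonyl, C3 with methyl, C4 with OH, C5) that carries an exocyclic C5=C6 double bond of Z geometry.
- C6 is bonded to the only stereocentre, C7 (S, methyl-bearing). One methylene (C8) separates C7 from an (E,E)-diene C9=C10–C11(CH3)=C12, and C13–C14 tether the diene to ring A.
- Ring A is a 2,4-disubstituted furan (O1', C2'–C5'): C4' carries C14 and C2' carries a methylene (C15) bonded to C3 of ring B, a 3-furyl group. This 2,4-pattern is not what direct substitution of a 3-alkylfuran delivers cleanly.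
- Fragile groups: both furans and especially the bis(furyl)methane (acid and oxidant sensitive), the conjugated diene, the acidic tetronic acid, and C7–H, which becomes vinylogously acidic once the ylidene lactone is in place.
- The real difficulty is C7. It has no neighbouring stereocentre or heteroatom, yet must be set in absolute terms together with the E geometry of C9=C10 three bonds away, and must survive formation of the Z-ylidene.
- Read with C6 as a carboxyl carbon, the array C6(=O)–C7(CH3)–C8–C9=C10 is a γ,δ-unsaturated α-methyl acid. The key step exploits this retron for a [3,3] shift, with the C10 carbinol of a doubly allylic alcohol as the easily set source of chirality.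

## Logic of the disconnections

**27 to 20 and 22.** The C5=C6 bond is cut (with the O-methyl group as protection of C4–OH), via 26 and 24. This removes ring T as a small achiral piece and leaves an α-methyl aldehyde. The forward aldol addition, elimination and demethylation must give the Z-ylidene without epimerizing C7; 22 comes from 21 by O-methylation.

**20 to 15 (key disconnection, via 19).** The C7–C8 bond is cut with transposition of the C9=C10 double bond to C8=C9 and return of oxygen to C10. In one sentence: an Ireland–Claisen rearrangement of the propanoate of a doubly allylic secondary carbinol builds the stereocentre and the E-diene at once. The gain is that the stereocentre, the C7–C8 bond and the C9=C10 geometry all derive from one carbinol carbon, and the chiral precursor 15 has no stereocentre other than that carbinol. The demand is threefold: a single ketene acetal geometry, a chair transition state, and rearrangement through the vinyl arm rather than the trisubstituted arm.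

**15 to 11 and 12 (via 14 and 13).** The ester C–O bond and the C9–C10 bond are cut. The carbinol is made by vinyl addition to an enal and resolved, so the chirality is introduced on a simple secondary alcohol. The forward demand is high enantiomeric purity of 14.

**11 to 9 and 10.** The C11=C12 bond is cut by cross-metathesis logic. This reduces the enal to a terminal alkene and a commodity aldehyde; the forward step must give the E isomer and leave the furans alone.

**9 to 7.** The O1'–C2' bond of ring A is cut, together with the hydrogen shift that makes C15 a methylene. Ring A and the bridging carbon then come from one acyclic enynol, and the 2,4-pattern is fixed by connectivity. The forward step requires 5-exo attack of the hydroxyl on the alkyne and a Z-enynol.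

**7 to 4 and 6; 4 to 1 and 2; 6 to 5.** The C(sp2)–C(sp) bond is cut (Sonogashira logic). The vinyl iodide is cut at the C–C bond formed by carbomagnesiation of 1 with 2, and the alkyne is traced to 5. All pieces are then three- to five-carbon commercial compounds; the demand is Z geometry in 4.

## Other disconnections considered

**Alternative 1:** (the first that comes to mind) Cut C10–C11 (sp2–sp2) in addition to C5=C6. The forward key step is a Suzuki–Miyaura coupling of vinyl iodide A1, made from the Roche ester, with alkenylboronate A2, giving silyl ether A3, which is then deprotected and oxidized to the same aldehyde as in the chosen route.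
- A2 needs boron on the methyl-bearing carbon of a 2-alkyne, a regiochemical problem in hydroboration.
- A1 needs protection, reduction, one-carbon homologation and a vinyl iodide synthesis.
- The stereocentre and the diene geometry are bought separately, at a higher step count with two protecting-group operations. The chosen plan creates both in one event from a carbinol that is one step from an enal.

**Alternative 2:** Cut the O1–C5 lactone bond and close ring T last by 5-exo-dig lactonization (AgNO3 or Ph3PAuCl/AgOTf) of enynoic acid A4, which would give the O-methyl ylidene directly.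
- The anti-oxymetalation would secure the Z geometry, but it competes with 6-endo closure to a pyranone.
- A4 still contains the C7 stereocentre, now propargylic, and the whole diene, so the hard part of the target is untouched by the key step.
- The (E)-β-methoxy enynoic acid needs a stereodefined β-halo-β-methoxy acrylate. The plan is longer and solves less.

**Alternative 3:** Cut C9=C10 by Julia–Kocienski olefination of aldehyde A5 (from the Roche ester by homologation) with allylic tetrazolyl sulfone A6.
- The plan is convergent, but allylic sulfone anions are ambident and give E/Z mixtures at the new diene bond.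
- A5 needs protecting-group and homologation steps, and the stereocentre comes from the chiral pool without any stereochemical economy.
- The chosen [3,3] shift sets the E geometry through the chair and needs no protecting group on the chain.

Key step: step 9

Assumption: but-3-en-1-ylmagnesium bromide (THF solution), furan-3-carbaldehyde, methacrolein, vinylmagnesium bromide and 4-hydroxy-3-methylfuran-2(5H)-one are taken as purchasable, and the tetronic acid is treated as the 4-hydroxy tautomer written in the given SMILES.

## Route

Step 1
Reactants: 1 prop-2-yn-1-ol; 2 but-3-en-1-ylmagnesium bromide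
Product: 4 (2Z)-2-(but-3-en-1-yl)-3-iodoprop-2-en-1-ol, via alkenylmagnesium chelate 3 (not isolated)
Conditions: 2 (2.5 equiv), CuI (10 mol %), THF, −10 to 23 °C; then I2, −78 to 0 °C; aq NH4Cl/Na2S2O3
Reagents that add atoms: iodine, II
Why: Copper-catalysed anti-carbomagnesiation of the propargylic alkoxide places the butenyl group on the internal carbon and magnesium on the terminal carbon inside the five-membered alkoxide chelate 3; iodinolysis with retention should give the Z vinyl iodide with iodine cis to CH2OH.

Step 2
Reactants: 5 furan-3-carbaldehyde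
Product: 6 3-ethynylfuran
Conditions: dimethyl (1-diazo-2-oxopropyl)phosphonate, K2CO3, MeOH, 0 to 23 °C; product kept as an ethereal solution
Reagents that add atoms: dimethyl (1-diazo-2-oxopropyl)phosphonate, CC(=O)C(=[N+]=[N-])P(=O)(OC)OC
Why: Seyferth–Gilbert homologation with the Ohira–Bestmann reagent converts the aldehyde into the terminal alkyne under mild base; the volatile alkyne is not concentrated to dryness.

Step 3
Reactants: 4 (2Z)-2-(but-3-en-1-yl)-3-iodoprop-2-en-1-ol; 6 3-ethynylfuran
Product: 7 (2Z)-2-(but-3-en-1-yl)-5-(furan-3-yl)pent-2-en-4-yn-1-ol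
Conditions: Pd(PPh3)2Cl2 (2 mol %), CuI (4 mol %), Et3N, THF, 23 °C
Reagents that add atoms: none
Why: Sonogashira coupling of a vinyl iodide runs at room temperature with retention of alkene geometry and tolerates the free hydroxyl, so the hydroxymethyl group and the alkyne end up cis as the cyclization requires.

Step 4
Reactants: 7 (2Z)-2-(but-3-en-1-yl)-5-(furan-3-yl)pent-2-en-4-yn-1-ol
Product: 9 4-(but-3-en-1-yl)-2-(furan-3-ylmethyl)furan, via ylidene dihydrofuran 8 (not isolated)
Conditions: PdI2 (2 mol %), KI (4 mol %), N,N-dimethylacetamide, 60 °C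
Reagents that add atoms: none
Why: Cycloisomerization of a (Z)-2-en-4-yn-1-ol: anti 5-exo-dig oxypalladation of the alkyne by the hydroxyl and protodepalladation give 8, which aromatizes by a 1,3-hydrogen shift; the two alkyne carbons become C2' of ring A and the bridging methylene C15, so the 2,4-pattern follows from connectivity.

Step 5
Reactants: 9 4-(but-3-en-1-yl)-2-(furan-3-ylmethyl)furan; 10 2-methylprop-2-enal
Product: 11 (2E)-5-[5-(furan-3-ylmethyl)furan-3-yl]-2-methylpent-2-enal
Conditions: 10 (5 equiv), second-generation Hoveyda–Grubbs catalyst RuCl2(H2IMes)(=CH-C6H4-2-OiPr) (5 mol %), CH2Cl2, 40 °C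
Reagents that add atoms: none
Why: Olefin cross-metathesis of a terminal alkene with excess methacrolein should give the trisubstituted enal with the thermodynamically preferred E geometry; the aromatic furans are not expected to enter the metathesis.

Step 6
Reactants: 11 (2E)-5-[5-(furan-3-ylmethyl)furan-3-yl]-2-methylpent-2-enal; 12 vinylmagnesium bromide
Product: 13 rac-(4E)-7-[5-(furan-3-ylmethyl)furan-3-yl]-4-methylhepta-1,4-dien-3-ol
Conditions: THF, −78 °C; aq NH4Cl
Reagents that add atoms: none
Why: 1,2-Addition of a vinyl Grignard reagent to an α-branched enal at low temperature; C10 is formed racemic here and is resolved in step 7.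

Step 7
Reactants: 13 rac-(4E)-7-[5-(furan-3-ylmethyl)furan-3-yl]-4-methylhepta-1,4-dien-3-ol
Product: 14 (3S,4E)-7-[5-(furan-3-ylmethyl)furan-3-yl]-4-methylhepta-1,4-dien-3-ol
Conditions: Novozym 435 (immobilized Candida antarctica lipase B), vinyl acetate, tert-butyl methyl ether, 30 °C, stopped slightly past half conversion; chromatography
Reagents that add atoms: none
Why: Lipase-catalysed kinetic resolution by transesterification: by the empirical size rule for secondary alcohols (vinyl as the medium group, the 1-methylalkenyl chain as the large group) the R enantiomer should be acetylated, so running past half conversion should leave the S alcohol in high enantiomeric purity.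

Step 8
Reactants: 14 (3S,4E)-7-[5-(furan-3-ylmethyl)furan-3-yl]-4-methylhepta-1,4-dien-3-ol
Product: 15 (3S,4E)-7-[5-(furan-3-ylmethyl)furan-3-yl]-4-methylhepta-1,4-dien-3-yl propanoate
Conditions: propanoic anhydride, Et3N, 4-(dimethylamino)pyridine (cat.), CH2Cl2, 0 °C
Reagents that add atoms: propanoic anhydride, CCC(=O)OC(=O)CC
Why: Nucleophile-catalysed acylation under basic conditions avoids ionization of the doubly allylic C10–O bond; the stereocentre is not touched.

Step 9
Reactants: 15 (3S,4E)-7-[5-(furan-3-ylmethyl)furan-3-yl]-4-methylhepta-1,4-dien-3-yl propanoate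
Product: 19 (2S,4E,6E)-9-[5-(furan-3-ylmethyl)furan-3-yl]-2,6-dimethylnona-4,6-dien-1-ol, via lithium enolate 16 (not isolated), via silyl ketene acetal 17 (not isolated), via trimethylsilyl ester 18 (not isolated)
Conditions: LiN(iPr)2 (1.2 equiv), THF, −78 °C; Me3SiCl/Et3N, −78 to 23 °C, then 40 °C; then LiAlH4, THF, 0 °C
Reagents that add atoms: none
Why: Ireland–Claisen rearrangement of the propanoate of a secondary doubly allylic alcohol with reductive work-up. Kinetic deprotonation by LiN(iPr)2 in THF through the closed transition state gives enolate 16 with methyl trans to O–Li, and O-silylation fixes this as the (E)-ketene acetal 17. 17 then undergoes a concerted suprafacial [3,3] shift through a chair in which O–C10–C9=C8 is the allyl part, the C10–O bond breaking as C7–C8 forms; no ring is closed. The bulky 1-methylalkenyl group on C10 sits pseudo-equatorial, which makes the new C9=C10 bond E; with the ketene acetal methyl then pseudo-axial (cis to the allylic oxygen), C8 bonds to the face of C7 that gives S, so C7 is controlled jointly by the C10 configuration, the ketene acetal geometry and the chair. The selectivity needed is between the two allyl arms: bond formation at the unsubstituted terminus C8 should win over C12, which is substituted and whose arm carries the C11 methyl on the central allyl carbon, where it clashes with pseudo-axial groups in the chair. The closest known reaction type is the ester enolate Claisen rearrangement of propanoates of enantioenriched secondary allylic alcohols with transfer of chirality to the α-carbon. LiAlH4 then reduces silyl ester 18 in the same flask, so the acid is never isolated.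

Step 10
Reactants: 19 (2S,4E,6E)-9-[5-(furan-3-ylmethyl)furan-3-yl]-2,6-dimethylnona-4,6-dien-1-ol
Product: 20 (2S,4E,6E)-9-[5-(furan-3-ylmethyl)furan-3-yl]-2,6-dimethylnona-4,6-dienal
Conditions: Dess–Martin periodinane, pyridine, CH2Cl2, 0 °C; used without delay
Reagents that add atoms: none
Why: Dess–Martin oxidation under buffered, non-enolizing conditions should give the α-branched aldehyde without epimerization at C7 and without attack on the furans or the diene.

Step 11
Reactants: 21 4-hydroxy-3-methylfuran-2(5H)-one
Product: 22 4-methoxy-3-methylfuran-2(5H)-one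
Conditions: dimethyl sulfate, K2CO3, acetone, reflux
Reagents that add atoms: dimethyl sulfate, COS(=O)(=O)OC
Why: O-Alkylation of the vinylogous acid; C3 is already substituted, so methylation at O4 to the vinylogous ester should dominate.

Step 12
Reactants: 22 4-methoxy-3-methylfuran-2(5H)-one; 20 (2S,4E,6E)-9-[5-(furan-3-ylmethyl)furan-3-yl]-2,6-dimethylnona-4,6-dienal
Product: 24 5-[(2S,4E,6E)-9-[5-(furan-3-ylmethyl)furan-3-yl]-1-hydroxy-2,6-dimethylnona-4,6-dien-1-yl]-4-methoxy-3-methylfuran-2(5H)-one (mixture at C5 and C6), via lithiated tetronate 23 (not isolated)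
Conditions: LiN(iPr)2, THF, −78 °C; then 20, −78 °C; AcOH quench at −78 °C
Reagents that add atoms: none
Why: Vinylogous aldol addition: deprotonation at C5 gives the 2-oxidofuran 23, which adds to the aldehyde through C5 faster than it enolizes 20 at −78 °C; the two new centres are removed in step 13, so their configuration does not matter.

Step 13
Reactants: 24 5-[(2S,4E,6E)-9-[5-(furan-3-ylmethyl)furan-3-yl]-1-hydroxy-2,6-dimethylnona-4,6-dien-1-yl]-4-methoxy-3-methylfuran-2(5H)-one
Product: 26 (5Z)-5-[(2S,4E,6E)-9-[5-(furan-3-ylmethyl)furan-3-yl]-2,6-dimethylnona-4,6-dien-1-ylidene]-4-methoxy-3-methylfuran-2(5H)-one, via mesylate 25 (not isolated)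
Conditions: MeSO2Cl, Et3N, CH2Cl2, 0 °C; then 1,8-diazabicyclo[5.4.0]undec-7-ene, 0 to 23 °C
Reagents that add atoms: none
Why: Mesylation followed by E1cB elimination through the C5 anion; the Z isomer (C7 cis to O1) should be favoured because the E isomer suffers allylic strain with the C4 methoxy group, and short exposure to the amidine base should leave C7 intact.

Step 14
Reactants: 26 (5Z)-5-[(2S,4E,6E)-9-[5-(furan-3-ylmethyl)furan-3-yl]-2,6-dimethylnona-4,6-dien-1-ylidene]-4-methoxy-3-methylfuran-2(5H)-one
Product: 27 (5Z)-5-[(2S,4E,6E)-9-[5-(furan-3-ylmethyl)furan-3-yl]-2,6-dimethylnona-4,6-dien-1-ylidene]-4-hydroxy-3-methylfuran-2(5H)-one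
Conditions: LiCl, DMSO, 60 °C; then cold dilute HCl to pH 3
Reagents that add atoms: none
Why: SN2 demethylation of the vinylogous methyl ester by chloride in a dipolar aprotic solvent releases the lithium tetronate, which is protonated on work-up; these neutral nucleophilic conditions should not affect the furans, the diene or C7.

## Compound list

1 | prop-2-yn-1-ol | C#CCO | starting material
2 | but-3-en-1-ylmagnesium bromide | C=CCC[Mg]Br | starting material
3 | 4-(but-3-en-1-yl)-2,5-dihydro-1,2-oxamagnesole (cyclic alkenylmagnesium alkoxide) | C=CCCC1=C[Mg]OC1 | intermediate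
4 | (2Z)-2-(but-3-en-1-yl)-3-iodoprop-2-en-1-ol | OC/C(CCC=C)=C\I | intermediate
5 | furan-3-carbaldehyde | O=Cc1ccoc1 | starting material
6 | 3-ethynylfuran | C#Cc1ccoc1 | intermediate
7 | (2Z)-2-(but-3-en-1-yl)-5-(furan-3-yl)pent-2-en-4-yn-1-ol | OC/C(CCC=C)=C\C#Cc1ccoc1 | intermediate
8 | (2Z)-4-(but-3-en-1-yl)-2-(furan-3-ylmethylidene)-2,5-dihydrofuran | C=CCCC1=C/C(=C/c2ccoc2)OC1 | intermediate
9 | 4-(but-3-en-1-yl)-2-(furan-3-ylmethyl)furan | C=CCCc1coc(Cc2ccoc2)c1 | intermediate
10 | 2-methylprop-2-enal (methacrolein) | C=C(C)C=O | starting material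
11 | (2E)-5-[5-(furan-3-ylmethyl)furan-3-yl]-2-methylpent-2-enal | O=C/C(C)=C/CCc1coc(Cc2ccoc2)c1 | intermediate
12 | vinylmagnesium bromide | C=C[Mg]Br | starting material
13 | rac-(4E)-7-[5-(furan-3-ylmethyl)furan-3-yl]-4-methylhepta-1,4-dien-3-ol | C=CC(O)/C(C)=C/CCc1coc(Cc2ccoc2)c1 | intermediate
14 | (3S,4E)-7-[5-(furan-3-ylmethyl)furan-3-yl]-4-methylhepta-1,4-dien-3-ol | C=C[C@H](O)/C(C)=C/CCc1coc(Cc2ccoc2)c1 | intermediate
15 | (3S,4E)-7-[5-(furan-3-ylmethyl)furan-3-yl]-4-methylhepta-1,4-dien-3-yl propanoate | CCC(=O)O[C@@H](C=C)/C(C)=C/CCc1coc(Cc2ccoc2)c1 | intermediate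
16 | lithium enolate of 15 (methyl trans to O–Li) | C/C=C(/O[Li])O[C@@H](C=C)/C(C)=C/CCc1coc(Cc2ccoc2)c1 | intermediate
17 | (E)-O-trimethylsilyl ketene acetal of 15 (methyl trans to OSiMe3) | C/C=C(/O[Si](C)(C)C)O[C@@H](C=C)/C(C)=C/CCc1coc(Cc2ccoc2)c1 | intermediate
18 | trimethylsilyl (2S,4E,6E)-9-[5-(furan-3-ylmethyl)furan-3-yl]-2,6-dimethylnona-4,6-dienoate | C[Si](C)(C)OC(=O)[C@@H](C)C/C=C/C(C)=C/CCc1coc(Cc2ccoc2)c1 | intermediate
19 | (2S,4E,6E)-9-[5-(furan-3-ylmethyl)furan-3-yl]-2,6-dimethylnona-4,6-dien-1-ol | OC[C@@H](C)C/C=C/C(C)=C/CCc1coc(Cc2ccoc2)c1 | intermediate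
20 | (2S,4E,6E)-9-[5-(furan-3-ylmethyl)furan-3-yl]-2,6-dimethylnona-4,6-dienal | O=C[C@@H](C)C/C=C/C(C)=C/CCc1coc(Cc2ccoc2)c1 | intermediate
21 | 4-hydroxy-3-methylfuran-2(5H)-one | CC1=C(O)COC1=O | starting material
22 | 4-methoxy-3-methylfuran-2(5H)-one | CC1=C(OC)COC1=O | intermediate
23 | lithium 4-methoxy-3-methylfuran-2-olate | [Li]OC1=C(C)C(OC)=CO1 | intermediate
24 | 5-[(2S,4E,6E)-9-[5-(furan-3-ylmethyl)furan-3-yl]-1-hydroxy-2,6-dimethylnona-4,6-dien-1-yl]-4-methoxy-3-methylfuran-2(5H)-one (mixture at C5 and C6) | CC1=C(OC)C(C(O)[C@@H](C)C/C=C/C(C)=C/CCc2coc(Cc3ccoc3)c2)OC1=O | intermediate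
25 | methanesulfonate of 24 | CC1=C(OC)C(C(OS(C)(=O)=O)[C@@H](C)C/C=C/C(C)=C/CCc2coc(Cc3ccoc3)c2)OC1=O | intermediate
26 | (5Z)-5-[(2S,4E,6E)-9-[5-(furan-3-ylmethyl)furan-3-yl]-2,6-dimethylnona-4,6-dien-1-ylidene]-4-methoxy-3-methylfuran-2(5H)-one | CC1=C(OC)/C(=C/[C@@H](C)C/C=C/C(C)=C/CCc2coc(Cc3ccoc3)c2)OC1=O | intermediate
27 | (5Z)-5-[(2S,4E,6E)-9-[5-(furan-3-ylmethyl)furan-3-yl]-2,6-dimethylnona-4,6-dien-1-ylidene]-4-hydroxy-3-methylfuran-2(5H)-one | CC1=C(O)/C(=C/[C@@H](C)C/C=C/C(C)=C/CCc2coc(Cc3ccoc3)c2)OC1=O | target

## Step count and least certain steps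

Total step count: 14. Longest linear sequence: 12 (steps 1, 3 to 10, 12 to 14).

**Step 9 (key step).**
- The most likely failure is leakage in ketene acetal geometry. The terminus C8 is unsubstituted, so the minor geometry leads to the enantiomer at C7, not to a separable diastereomer, and the enantiomeric purity is eroded.
- Rearrangement through the trisubstituted arm and thermal allylic transposition of the doubly allylic ester are the other possible losses.
- A more E-selective enolization (LiN(SiMe3)2 with Et3N in toluene) is the first remedy at the level of conditions.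
- The fallback changes the way C7 is set. It sets out from 11 and comes back at 19:
  - Horner–Wadsworth–Emmons reaction of 11 with triethyl phosphonoacetate (NaH, THF) gives ethyl (2E,4E)-dienoate F1.
  - Reduction with iBu2AlH gives dienol F2, and Appel bromination (CBr4, PPh3) gives dienyl bromide F3.
  - Alkylation of the sodium enolate of commercial (4R)-4-benzyl-3-propanoyl-1,3-oxazolidin-2-one (NaN(SiMe3)2, THF, −78 °C) with F3 gives imide F4. Here the auxiliary sets C7, and the minor diastereomer can be removed by chromatography.
  - LiBH4 reduction gives 19.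

**Step 1.**
- Carbomagnesiation with a functionalized primary Grignard reagent may stall at the propargylic alkoxide or lose regiocontrol, because the copper-catalysed addition competes with simple protonolysis and with reagent decomposition.
- The fallback builds ring A by directed metalation instead of cyclization. It sets out from 5 and comes back at 9:
  - 5 is masked in situ as its lithium morpholide adduct, lithiated at C5 with sec-butyllithium and alkylated with purchased 3-(bromomethyl)furan to give 5-(furan-3-ylmethyl)furan-3-carbaldehyde F5.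
  - NaBH4 reduction gives alcohol F6, and PBr3 (Et2O, −20 °C, used crude) gives bromide F7.
  - Coupling with allylmagnesium bromide gives 9.

**Step 5.**
- Cross-metathesis may suffer from catalyst inhibition by the furan oxygens or from incomplete E control, since the trisubstituted alkene forms slowly and secondary metathesis is limited.
- The fallback sets out from 9 and comes back at 11: dihydroxylation of the terminal alkene (OsO4 cat., N-methylmorpholine N-oxide) and cleavage with NaIO4 give 3-[5-(furan-3-ylmethyl)furan-3-yl]propanal F8. A Wittig reaction with 2-(triphenylphosphoranylidene)propanal (toluene, 90 °C) then gives 11.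

**Step 7.**
- Enantiomer discrimination by the lipase may be insufficient, because both carbinol substituents are sp2 groups and the size difference between vinyl and the 1-methylalkenyl chain is the only handle.
- The fallback sets out from 13 and comes back at 14: Sharpless kinetic resolution (Ti(OiPr)4, D-(−)-diisopropyl tartrate, tert-butyl hydroperoxide, 4 Å sieves, CH2Cl2, −20 °C). The R enantiomer is consumed by epoxidation of its trisubstituted alkene to epoxy alcohol F9, and the S alcohol 14 is recovered.

**Step 13.**
- Base-mediated γ-deprotonation at C7 of the ylidene product would cause epimerization, and incomplete Z control is possible; both arise from the extended enolate that the amidine base can form.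
- The fallback forms C5=C6 by olefination. It sets out from 22 and comes back at 26:
  - Radical bromination at C5 (N-bromosuccinimide, PhCF3, light) gives 5-bromo tetronate F10.
  - Arbuzov reaction with P(OEt)3 gives phosphonate F11.
  - Horner–Wadsworth–Emmons reaction of F11 with 20 (LiCl, iPr2NEt, MeCN) gives 26 under milder base and without a sulfonate intermediate.

## Further compounds

F1 | step 9 | ethyl (2E,4E)-7-[5-(furan-3-ylmethyl)furan-3-yl]-4-methylhepta-2,4-dienoate | CCOC(=O)/C=C/C(C)=C/CCc1coc(Cc2ccoc2)c1
F2 | step 9 | (2E,4E)-7-[5-(furan-3-ylmethyl)furan-3-yl]-4-methylhepta-2,4-dien-1-ol | OC/C=C/C(C)=C/CCc1coc(Cc2ccoc2)c1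
F3 | step 9 | 4-[(3E,5E)-7-bromo-4-methylhepta-3,5-dien-1-yl]-2-(furan-3-ylmethyl)furan | BrC/C=C/C(C)=C/CCc1coc(Cc2ccoc2)c1
F4 | step 9 | (4R)-4-benzyl-3-[(2S,4E,6E)-9-[5-(furan-3-ylmethyl)furan-3-yl]-2,6-dimethylnona-4,6-dienoyl]-1,3-oxazolidin-2-one | O=C([C@@H](C)C/C=C/C(C)=C/CCc1coc(Cc2ccoc2)c1)N1[C@H](Cc2ccccc2)COC1=O
F5 | step 1 | 5-(furan-3-ylmethyl)furan-3-carbaldehyde | O=Cc1coc(Cc2ccoc2)c1
F6 | step 1 | [5-(furan-3-ylmethyl)furan-3-yl]methanol | OCc1coc(Cc2ccoc2)c1
F7 | step 1 | 4-(bromomethyl)-2-(furan-3-ylmethyl)furan | BrCc1coc(Cc2ccoc2)c1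
F8 | step 5 | 3-[5-(furan-3-ylmethyl)furan-3-yl]propanal | O=CCCc1coc(Cc2ccoc2)c1
F9 | step 7 | (1R)-1-[(2R,3R)-3-{2-[5-(furan-3-ylmethyl)furan-3-yl]ethyl}-2-methyloxiran-2-yl]prop-2-en-1-ol | C=C[C@@H](O)[C@@]1(C)O[C@@H]1CCc1coc(Cc2ccoc2)c1
F10 | step 13 | 5-bromo-4-methoxy-3-methylfuran-2(5H)-one | CC1=C(OC)C(Br)OC1=O
F11 | step 13 | diethyl (3-methoxy-4-methyl-5-oxo-2,5-dihydrofuran-2-yl)phosphonate | CCOP(=O)(OCC)C1OC(=O)C(C)=C1OC
A1 | alternative 1 | tert-butyl{[(2S,4E)-5-iodo-2-methylpent-4-en-1-yl]oxy}dimethylsilane | CC(C)(C)[Si](C)(C)OC[C@@H](C)C/C=C/I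
A2 | alternative 1 | 2-[(2Z)-5-[5-(furan-3-ylmethyl)furan-3-yl]pent-2-en-2-yl]-4,4,5,5-tetramethyl-1,3,2-dioxaborolane | CC1(C)OB(OC1(C)C)/C(C)=C/CCc1coc(Cc2ccoc2)c1
A3 | alternative 1 | tert-butyl{[(2S,4E,6E)-9-[5-(furan-3-ylmethyl)furan-3-yl]-2,6-dimethylnona-4,6-dien-1-yl]oxy}dimethylsilane | CC(C)(C)[Si](C)(C)OC[C@@H](C)C/C=C/C(C)=C/CCc1coc(Cc2ccoc2)c1
A4 | alternative 2 | (2E,6S,8E,10E)-13-[5-(furan-3-ylmethyl)furan-3-yl]-3-methoxy-2,6,10-trimethyltrideca-2,8,10-trien-4-ynoic acid | OC(=O)/C(C)=C(OC)\C#C[C@@H](C)C/C=C/C(C)=C/CCc1coc(Cc2ccoc2)c1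
A5 | alternative 3 | (3S)-4-{[tert-butyl(dimethyl)silyl]oxy}-3-methylbutanal | CC(C)(C)[Si](C)(C)OC[C@@H](C)CC=O
A6 | alternative 3 | 5-{[(2E)-5-[5-(furan-3-ylmethyl)furan-3-yl]-2-methylpent-2-en-1-yl]sulfonyl}-1-phenyl-1H-tetrazole | O=S(=O)(C/C(C)=C/CCc1coc(Cc2ccoc2)c1)c1nnnn1-c1ccccc1
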